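Ring C of the chromanone is cut at C3–C4 and at O1–C2. The C4 carbonyl carbon sits on C4a of ring B between the C5 methyl group and the C8a oxygen, so ring B plus C4 is an orsellinic acid, and C3–C2(CH3)2 is isobutylene. In one operation the acylium ion of 2,4-dimethoxy-6-methylbenzoyl chloride acylates isobutylene and the ortho methoxy oxygen traps the tertiary cation with loss of its methyl group, which gives the 2,2-dimethylchromanone. Ring B is then oxygenated at C6 (formylation, Dakin), joined to ring A by Ullmann ether synthesis and lactonised to the depsidone, and ring A is formylated last.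

Key step: step 1

Remark: ring A is the benzene ring that carries CHO, OH and CH3, ring B is the benzene ring of the chromanone and ring C is the dihydropyranone; chromanone numbering (O1 to C8a) is used for rings B and C. The target has no stereocentre; the transient α-chloro ethers 6 and 16 are racemic. Compounds 1, 2 and 10 are taken as catalogue materials.

Step 1
Reactants: 1 2,4-dimethoxy-6-methylbenzoic acid; 2 isobutylene (2-methylpropene)
Product: 5 7-methoxy-2,2,5-trimethylchroman-4-one, via acid chloride 3 (not isolated), via β-chloro ketone 4 (not isolated)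
Conditions: (COCl)2, cat. DMF, CH2Cl2, rt, evaporate; AlCl3 (2.5 equiv), CH2Cl2, −40 °C, 2 added slowly, then rt; aq. HCl
Reagents that add atoms: none
Why: AlCl3 ionises acid chloride 3 to a 2,6-disubstituted aroyl cation that adds to the CH2 terminus of isobutylene (C4–C3 bond), the tertiary cation resting as β-chloro ketone 4; on warming, re-ionised 4 is captured by the oxygen of the ortho methoxy group and chloride removes the methyl group of the resulting oxonium ion as CH3Cl (O1–C2 bond). The closest known reaction types are the Friedel–Crafts (Kondakov, Darzens–Nenitzescu) acylation of alkenes by acyl chlorides and the domino acylation/demethylative annulation of 2-methoxybenzoyl chlorides with alkynes to chromones. Ring C closes as a six-membered ring by 6-exo-tet (SN1-like) attack of oxygen on the tertiary centre with chloride as the external leaving group; any 2'-hydroxy enone formed by elimination and chelation-controlled demethylation would close by 6-endo-trig oxa-Michael addition to the same product. No stereocentre is formed. The step needs Markovnikov regiochemistry, secured by the tertiary cation, and loss of only one methyl ether, secured because only the ortho oxygen can reach the cation or chelate aluminium with the ketone. Both ortho positions of the aroyl ring are substituted, so the usual indanone closure of such cations is blocked, and slow addition of the alkene to the preformed acylium complex should limit oligomerisation of isobutylene.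

Step 2
Reactants: 5 7-methoxy-2,2,5-trimethylchroman-4-one
Product: 7 7-methoxy-2,2,5-trimethyl-4-oxochroman-6-carbaldehyde, via α-chloro ether 6 (not isolated)
Conditions: Cl2CHOMe, TiCl4, CH2Cl2, 0 °C → rt; aq. HCl
Reagents that add atoms: dichloromethyl methyl ether, COC(Cl)Cl; water, O
Why: Rieche formylation (electrophilic aromatic substitution) should go to C6, para to O1 and ortho to the 7-methoxy group, because 3,5-dialkoxytoluenes react next to the methyl group and not between the two oxygens (C8); hydrolysis of α-chloro ether 6 on work-up frees the aldehyde.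

Step 3
Reactants: 7 7-methoxy-2,2,5-trimethyl-4-oxochroman-6-carbaldehyde
Product: 9 6-hydroxy-7-methoxy-2,2,5-trimethylchroman-4-one, via aryl formate 8 (not isolated)
Conditions: mCPBA, CH2Cl2, rt; then K2CO3, MeOH, 0 °C
Reagents that add atoms: mCPBA, OOC(=O)c1cccc(Cl)c1
Why: Dakin-type Baeyer–Villiger oxidation, in which the electron-rich aryl group of the ortho-methoxy benzaldehyde migrates to give aryl formate 8 that mild methanolysis cleaves to the phenol, while the aryl alkyl ketone of ring C reacts too slowly with mCPBA to interfere.

Step 4
Reactants: 10 4-methoxy-2-methylbenzoic acid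
Product: 11 2-iodo-4-methoxy-6-methylbenzoic acid
Conditions: [Cp*IrCl2]2 (cat.), NIS, (CF3)2CHOH, rt
Reagents that add atoms: N-iodosuccinimide, O=C1CCC(=O)N1I
Why: Carboxylate-directed ortho C–H iodination (cyclometalation at iridium, then iodination of the metallacycle by NIS) should hit the only free position ortho to the carboxyl group faster than undirected iodination next to the methoxy group.

Step 5
Reactants: 9 6-hydroxy-7-methoxy-2,2,5-trimethylchroman-4-one; 11 2-iodo-4-methoxy-6-methylbenzoic acid
Product: 12 4-methoxy-2-[(7-methoxy-2,2,5-trimethyl-4-oxochroman-6-yl)oxy]-6-methylbenzoic acid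
Conditions: CuI (cat.), Cs2CO3, pyridine, 115 °C; aq. HCl
Reagents that add atoms: none
Why: Ullmann diaryl ether synthesis, in which the ortho carboxylate binds copper and activates the neighbouring C–I bond (the ortho-halobenzoic acid effect), which should compensate for the doubly ortho-substituted phenoxide of 9, whose C6 hydroxyl is the only free OH.

Step 6
Reactants: 12 4-methoxy-2-[(7-methoxy-2,2,5-trimethyl-4-oxochroman-6-yl)oxy]-6-methylbenzoic acid
Product: 13 4-hydroxy-2-[(7-hydroxy-2,2,5-trimethyl-4-oxochroman-6-yl)oxy]-6-methylbenzoic acid
Conditions: BBr3, CH2Cl2, −78 °C → rt; H2O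
Reagents that add atoms: none
Why: Lewis acid ether cleavage, in which bromide attacks the methyl group of each boron-complexed aryl methyl ether (SN2), so both methyl ethers fall while the diaryl ether and the weakly basic, ketone-conjugated ring C oxygen should survive; any ring-opened 2'-hydroxy enone would close again on work-up.

Step 7
Reactants: 13 4-hydroxy-2-[(7-hydroxy-2,2,5-trimethyl-4-oxochroman-6-yl)oxy]-6-methylbenzoic acid
Product: 15 deformyl-mollicellin A (the depsidone lacking the ring A formyl group), via O-acylisourea 14 (not isolated)
Conditions: DCC, THF, rt, high dilution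
Reagents that add atoms: none
Why: Carbodiimide (Steglich-type) lactonisation, in which the ring B 7-hydroxyl next to the ether bridge attacks O-acylisourea 14 in a 7-exo-trig closure; the ring A hydroxyl cannot reach its own carboxyl, dilution suppresses oligomers, and xanthone formation is excluded because both ring B positions ortho to the bridge are substituted.

Step 8
Reactants: 15 deformyl-mollicellin A
Product: 17 Mollicellin A, via α-chloro ether 16 (not isolated)
Conditions: Cl2CHOMe, TiCl4, CH2Cl2, 0 °C → rt; aq. HCl
Reagents that add atoms: dichloromethyl methyl ether, COC(Cl)Cl; water, O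
Why: Rieche formylation ortho to a phenol, in which the titanium phenoxide of ring A should direct the electrophile to the carbon between the hydroxyl and the bridging ether oxygen (the site formylated in orsellinates), ring B being deactivated by its ketone and aryl ester; hydrolysis of α-chloro ether 16 frees the aldehyde.

Compound list
1 | 2,4-dimethoxy-6-methylbenzoic acid | COc1cc(C)c(C(=O)O)c(OC)c1 | starting material
2 | isobutylene (2-methylpropene) | CC(C)=C | starting material
3 | 2,4-dimethoxy-6-methylbenzoyl chloride (not isolated) | COc1cc(C)c(C(=O)Cl)c(OC)c1 | intermediate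
4 | 3-chloro-1-(2,4-dimethoxy-6-methylphenyl)-3-methylbutan-1-one (not isolated) | COc1cc(C)c(C(=O)CC(C)(C)Cl)c(OC)c1 | intermediate
5 | 7-methoxy-2,2,5-trimethylchroman-4-one | COc1cc(C)c2C(=O)CC(C)(C)Oc2c1 | intermediate
6 | 6-[chloro(methoxy)methyl]-7-methoxy-2,2,5-trimethylchroman-4-one (racemic, not isolated) | COC(Cl)c1c(OC)cc2OC(C)(C)CC(=O)c2c1C | intermediate
7 | 7-methoxy-2,2,5-trimethyl-4-oxochroman-6-carbaldehyde | COc1cc2OC(C)(C)CC(=O)c2c(C)c1C=O | intermediate
8 | 7-methoxy-2,2,5-trimethyl-4-oxochroman-6-yl formate (not isolated) | COc1cc2OC(C)(C)CC(=O)c2c(C)c1OC=O | intermediate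
9 | 6-hydroxy-7-methoxy-2,2,5-trimethylchroman-4-one | COc1cc2OC(C)(C)CC(=O)c2c(C)c1O | intermediate
10 | 4-methoxy-2-methylbenzoic acid | COc1ccc(C(=O)O)c(C)c1 | starting material
11 | 2-iodo-4-methoxy-6-methylbenzoic acid | COc1cc(C)c(C(=O)O)c(I)c1 | intermediate
12 | 4-methoxy-2-[(7-methoxy-2,2,5-trimethyl-4-oxochroman-6-yl)oxy]-6-methylbenzoic acid | COc1cc(C)c(C(=O)O)c(Oc2c(OC)cc3OC(C)(C)CC(=O)c3c2C)c1 | intermediate
13 | 4-hydroxy-2-[(7-hydroxy-2,2,5-trimethyl-4-oxochroman-6-yl)oxy]-6-methylbenzoic acid | Cc1cc(O)cc(Oc2c(O)cc3OC(C)(C)CC(=O)c3c2C)c1C(=O)O | intermediate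
14 | O-acylisourea of acid 13 with N,N'-dicyclohexylcarbodiimide (not isolated) | Cc1cc(O)cc(Oc2c(O)cc3OC(C)(C)CC(=O)c3c2C)c1C(=O)OC(=NC1CCCCC1)NC1CCCCC1 | intermediate
15 | deformyl-mollicellin A: depsidone in which the ring A carboxyl is esterified to O7 of ring B and the ring A oxygen is bridged to C6 of ring B; ring A carries only OH and CH3 | Cc1cc(O)cc2c1C(=O)Oc1cc3OC(C)(C)CC(=O)c3c(C)c1O2 | intermediate
16 | depsidone 15 carrying a chloro(methoxy)methyl group on the ring A carbon between the hydroxyl and the bridging oxygen (racemic, not isolated) | Cc1cc(O)c(C(Cl)OC)c2c1C(=O)Oc1cc3c(c(C)c1O2)C(=O)CC(C)(C)O3 | intermediate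
17 | Mollicellin A | Cc1cc(O)c(C=O)c2c1C(=O)Oc1cc3c(c(C)c1O2)C(=O)CC(C)(C)O3 | target

Total steps: 8. Longest linear sequence: 7 (steps 1, 2, 3, 5, 6, 7, 8).

Steps most likely to fail

Step 1. Cationic oligomerisation of isobutylene may outrun acylation, or the tertiary cation may stall at the chloride or enone stage without the demethylative closure. The fallback forms the same two bonds in separate known operations; it sets out from 3 (made from 1 as in step 1 and freed from volatiles) and comes back at 5. Acylation of 2-methylprop-1-enylmagnesium bromide by 3 with catalytic Fe(acac)3 (THF, −78 °C) should give 1-(2,4-dimethoxy-6-methylphenyl)-3-methylbut-2-en-1-one F1. BCl3 (CH2Cl2, −78 → 0 °C) should cleave only the chelated ortho methyl ether to give 1-(2-hydroxy-4-methoxy-6-methylphenyl)-3-methylbut-2-en-1-one F2, which should close to 5 by oxa-Michael addition on K2CO3 in MeOH.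

Step 5. The iodo acid may be lost by protodeiodination while C–O bond formation at the doubly ortho-substituted phenoxide stays slow. The fallback is a copper-free aryl transfer from a diaryliodonium salt; it sets out from 11 (with 9 as partner) and comes back at 13. Esterification of 11 (MeI, K2CO3, DMF) gives methyl 2-iodo-4-methoxy-6-methylbenzoate F3. Oxidation with mCPBA and TsOH in MeCN followed by 1,3,5-trimethoxybenzene should give [5-methoxy-2-(methoxycarbonyl)-3-methylphenyl](2,4,6-trimethoxyphenyl)iodonium 4-methylbenzenesulfonate F4. With the potassium phenoxide of 9 (K2CO3, toluene, rt to 50 °C) the ester-bearing aryl group should be transferred, the trimethoxyphenyl group acting as the non-transferred ligand, to give methyl 4-methoxy-2-[(7-methoxy-2,2,5-trimethyl-4-oxochroman-6-yl)oxy]-6-methylbenzoate F5. BBr3 then cleaves both aryl methyl ethers and the hindered methyl ester in one operation to give 13.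

Step 8. Positional selectivity between the two carbons ortho to the ring A hydroxyl may be poor, with formylation between OH and CH3 competing with formylation between OH and the bridging oxygen. The fallback uses a temporary bromine block; it sets out from 15 and comes back at 17. NBS (MeCN, 0 °C) should brominate the ring A carbon between OH and CH3, the halogenation site of orsellinates, to give the bromo depsidone F6. Rieche formylation (Cl2CHOMe, TiCl4) can then only go to the carbon between OH and the bridging oxygen, giving the bromo aldehyde F7. Transfer hydrodebromination (Pd(OAc)2, PPh3, HCO2H, Et3N, DMF, 60 °C) should then give 17.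

Further compounds
F1 | step 1 | 1-(2,4-dimethoxy-6-methylphenyl)-3-methylbut-2-en-1-one | COc1cc(C)c(C(=O)C=C(C)C)c(OC)c1
F2 | step 1 | 1-(2-hydroxy-4-methoxy-6-methylphenyl)-3-methylbut-2-en-1-one | COc1cc(C)c(C(=O)C=C(C)C)c(O)c1
F3 | step 5 | methyl 2-iodo-4-methoxy-6-methylbenzoate | COC(=O)c1c(C)cc(OC)cc1I
F4 | step 5 | [5-methoxy-2-(methoxycarbonyl)-3-methylphenyl](2,4,6-trimethoxyphenyl)iodonium 4-methylbenzenesulfonate | COC(=O)c1c(C)cc(OC)cc1[I+]c1c(OC)cc(OC)cc1OC.Cc1ccc(cc1)S(=O)(=O)[O-]
F5 | step 5 | methyl 4-methoxy-2-[(7-methoxy-2,2,5-trimethyl-4-oxochroman-6-yl)oxy]-6-methylbenzoate | COC(=O)c1c(C)cc(OC)cc1Oc1c(OC)cc2OC(C)(C)CC(=O)c2c1C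
F6 | step 8 | depsidone 15 brominated on the ring A carbon between OH and CH3 | Cc1c(Br)c(O)cc2c1C(=O)Oc1cc3OC(C)(C)CC(=O)c3c(C)c1O2
F7 | step 8 | Mollicellin A brominated on the ring A carbon between OH and CH3 | Cc1c(Br)c(O)c(C=O)c2c1C(=O)Oc1cc3OC(C)(C)CC(=O)c3c(C)c1O2
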